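**Retrosynthetic overview**
1. Carbon sources: 1-triacontanol 1 is oxidised via aldehyde 2 to the C30 acid 3, and 4-methylresorcinol 4 is C-acetylated to acetophenone 5. Ring A (benzene) is bought, not built.
2. C2–C3 (Claisen) disconnection: N-acylimidazole 6 plus trilithium enolate 7 give the open-chain 1,3-diketone 8.
3. O1–C2 disconnection: 8 has a single ortho hydroxyl, so closing ring B (pyranone) to chromone 9 can only give the 6-methyl series. This avoids the 6-/8-methyl ambiguity of phloroglucinol-type precursors.
4. C5–O disconnection (key bond, made last): 9 is masked in the flask as 10, carbonyl-directed C5–H oxygenation gives 11, and hydrolysis gives target 12. Ring order: ring A comes from 4, and ring B is closed in the last flask just before the C5–O bond forms.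

Assumption: the SMILES holds no stereocentre or stereogenic double bond, so the target is achiral and no enantiocontrol is needed; the side chain is read as the unbranched C29 (nonacosyl) group.

**Step 1**
Reactants: 1 1-triacontanol
Product: 3 triacontanoic acid, via triacontanal 2 (not isolated)
Conditions: TEMPO (2,2,6,6-tetramethylpiperidin-1-oxyl, 0.2 equiv), PhI(OAc)2 (2.4 equiv), CHCl3–MeCN–H2O (5:3:1), 45 °C
Reagents that add atoms: water, SMILES O
Why: Oxoammonium (TEMPO)-catalysed alcohol oxidation with PhI(OAc)2 as terminal oxidant takes the primary alcohol to aldehyde 2, water hydrates 2, the hydrate is oxidised again to the acid, and the saturated chain offers no other reactive site.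

**Step 2**
Reactants: 4 4-methylresorcinol (4-methylbenzene-1,3-diol)
Product: 5 1-(2,4-dihydroxy-5-methylphenyl)ethan-1-one (2',4'-dihydroxy-5'-methylacetophenone)
Conditions: AcOH (solvent and reagent), ZnCl2 (1.5 equiv), 140 °C; dilute aq. HCl work-up
Reagents that add atoms: acetic acid, SMILES CC(=O)O
Why: In this Nencki reaction (ZnCl2-promoted Friedel–Crafts C-acylation of a phenol with a carboxylic acid), C6 of 4 is para to one hydroxyl and ortho to the other, which makes it the most nucleophilic and least crowded site, so the acetyl group enters there and the ortho-hydroxy ketone hydrogen bond stabilises the product.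

**Step 3**
Reactants: 3 triacontanoic acid; 5 2',4'-dihydroxy-5'-methylacetophenone
Product: 8 1-(2,4-dihydroxy-5-methylphenyl)dotriacontane-1,3-dione, via 1-triacontanoylimidazole 6 (not isolated), via trilithium enolate-bis(phenoxide) 7 (not isolated)
Conditions: 3, 1,1'-carbonyldiimidazole (1.05 equiv), THF, 50 °C; separately 5, LiN(SiMe3)2 (4.5 equiv), THF, −78 to −10 °C; combine, −10 to 40 °C; cold dilute aq. HCl
Reagents that add atoms: none
Why: In this crossed Claisen condensation (C-acylation of a ketone lithium enolate by an N-acylimidazole) the enolate carbon of trianion 7 is the most nucleophilic centre, any 2'-O-acyl ester formed on the side is carried to the same diketone by a base-induced Baker–Venkataraman acyl shift, and the stable diketonate protects 8 from a second acylation.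

**Step 4**
Reactants: 8 1-(2,4-dihydroxy-5-methylphenyl)dotriacontane-1,3-dione
Product: 12 5,7-dihydroxy-6-methyl-2-nonacosyl-4H-chromen-4-one, via 7-hydroxy-6-methyl-2-nonacosylchromone 9 (not isolated), via chromone 7-trifluoroacetate 10 (not isolated), via chromone 5,7-bis(trifluoroacetate) 11 (not isolated)
Conditions: CF3CO2H–1,2-dichloroethane (1:1), 70 °C, 1 h; then (CF3CO)2O (8 equiv), [RuCl2(p-cymene)]2 (5 mol%), PhI(OCOCF3)2 (1.6 equiv, in portions), 80 °C; evaporate; THF–H2O (4:1), 40 °C
Reagents that add atoms: [bis(trifluoroacetoxy)iodo]benzene, SMILES O=C(OI(OC(=O)C(F)(F)F)c1ccccc1)C(F)(F)F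
Why: Proposed new method: a one-flask dehydrative ring closure/carbonyl-directed peri C–H oxygenation started from the open-chain diketone, in which CF3CO2H closes the O1–C2 bond through the only ortho hydroxyl (hemiketal, then loss of water) and so creates the strongly Lewis-basic 4-pyranone carbonyl, (CF3CO)2O takes up the water and masks the 7-OH as an electron-poor trifluoroacetate that trivalent iodine does not attack, cationic divalent ruthenium binds the pyranone oxygen and cleaves the single peri C5–H bond by trifluoroacetate-assisted concerted metalation–deprotonation to a five-membered ruthenacycle, PhI(OCOCF3)2 raises it to tetravalent ruthenium, C–O reductive elimination gives the C5 trifluoroacetate, and the anhydrous medium followed by neutral hydrolysis frees both esters without ring opening and so without 6-/8-methyl scrambling; the closest known reaction type is the ruthenium-catalysed ketone-directed ortho C–H oxygenation of aryl ketones with trivalent iodine oxidants in CF3CO2H/(CF3CO)2O, which has not been run as a cascade from a 1,3-diketone that builds its own directing group, on a phenol masked only in the flask, or at a peri C–H wedged between the carbonyl and an ortho methyl group.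

**Compound list**
1 | 1-triacontanol | CCCCCCCCCCCCCCCCCCCCCCCCCCCCCCO | starting material
2 | triacontanal | CCCCCCCCCCCCCCCCCCCCCCCCCCCCCC=O | intermediate
3 | triacontanoic acid | CCCCCCCCCCCCCCCCCCCCCCCCCCCCCC(=O)O | intermediate
4 | 4-methylresorcinol | Cc1ccc(O)cc1O | starting material
5 | 1-(2,4-dihydroxy-5-methylphenyl)ethan-1-one | CC(=O)c1cc(C)c(O)cc1O | intermediate
6 | 1-triacontanoylimidazole | CCCCCCCCCCCCCCCCCCCCCCCCCCCCCC(=O)n1ccnc1 | intermediate
7 | trilithium enolate-bis(phenoxide) of 5 | [Li+].[Li+].[Li+].C=C([O-])c1cc(C)c([O-])cc1[O-] | intermediate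
8 | 1-(2,4-dihydroxy-5-methylphenyl)dotriacontane-1,3-dione | CCCCCCCCCCCCCCCCCCCCCCCCCCCCCC(=O)CC(=O)c1cc(C)c(O)cc1O | intermediate
9 | 7-hydroxy-6-methyl-2-nonacosyl-4H-chromen-4-one | CCCCCCCCCCCCCCCCCCCCCCCCCCCCCc1cc(=O)c2cc(C)c(O)cc2o1 | intermediate
10 | 6-methyl-2-nonacosyl-4-oxo-4H-chromen-7-yl trifluoroacetate | CCCCCCCCCCCCCCCCCCCCCCCCCCCCCc1cc(=O)c2cc(C)c(OC(=O)C(F)(F)F)cc2o1 | intermediate
11 | 6-methyl-2-nonacosyl-4-oxo-4H-chromene-5,7-diyl bis(trifluoroacetate) | CCCCCCCCCCCCCCCCCCCCCCCCCCCCCc1cc(=O)c2c(OC(=O)C(F)(F)F)c(C)c(OC(=O)C(F)(F)F)cc2o1 | intermediate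
12 | 5,7-dihydroxy-6-methyl-2-nonacosyl-4H-chromen-4-one (achiral) | CCCCCCCCCCCCCCCCCCCCCCCCCCCCCc1cc(=O)c2c(O)c(C)c(O)cc2o1 | target

**Step count and risks**

Total step count: 4. Longest linear sequence: 3 steps (1 → 3 → 8 → 12, that is steps 1, 3 and 4).

The three steps most likely to fail:

**Step 4 (the new cascade).**
- Risks: ruthenation may not occur at the crowded C5–H next to the 6-methyl group, or the oxidant may attack C3 or the benzylic methyl.
- Fallback (known chemistry only, from 6 back to 12): drop the C–H oxygenation and bring in all three ring oxygens from the start.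
- 2',4',6'-Trihydroxy-3'-methylacetophenone F1 is purchased, or made from 2-methylphloroglucinol with AcOH/BF3·OEt2. It is deprotonated with LiN(SiMe3)2 (5.5 equiv, THF) to the tetralithium enolate-tris(phenoxide) F2.
- F2 is C-acylated by 6 to give 1-(2,4,6-trihydroxy-3-methylphenyl)dotriacontane-1,3-dione F3.
- H2SO4 (cat.) in AcOH at 100 °C cyclodehydrates F3 through either ortho hydroxyl. This gives 12 together with 5,7-dihydroxy-8-methyl-2-nonacosylchromone F4.
- 12 is obtained pure by chromatography and recrystallisation, and HMBC from the chelated 5-OH proton tells the isomers apart. The price of this fallback is the loss of regiocontrol.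

**Step 3 (polyanion acylation with a waxy acyl donor).**
- Risks: 6 may precipitate at low temperature, or O-acylation may occur at the 4'-oxygen.
- Fallback (from 3 and 5 back to 8): use intramolecular rather than intermolecular acyl transfer, a Baker–Venkataraman route.
- 3 is converted with SOCl2 (toluene, 70 °C) into triacontanoyl chloride F5.
- 5 is esterified on both hydroxyls (F5 2.2 equiv, pyridine, toluene, 60 °C) to 4-acetyl-6-methyl-1,3-phenylene bis(triacontanoate) F6.
- KOH powder in pyridine at 50 °C shifts the 2'-acyl group onto the acetyl carbon, giving 5-hydroxy-2-methyl-4-(3-oxodotriacontanoyl)phenyl triacontanoate F7.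
- The remaining ester of F7 is cleaved in the same flask with aq. KOH–THF. Acidification gives 8 and returns one equivalent of 3.

**Step 1 (oxidation of a poorly soluble wax alcohol).**
- Risks: the conversion may stall, or hemiacetal oxidation may form the wax ester.
- Fallback (from 1 back to 9): work at the aldehyde oxidation level, so no acid is needed.
- The same TEMPO/PhI(OAc)2 couple (1.1 equiv) in dry CHCl3 stops at aldehyde 2, which is isolated.
- Kabbe condensation of 2 with 5 (pyrrolidine 0.5 equiv, toluene–EtOH, reflux; aldol condensation then oxa-Michael closure) gives racemic 7-hydroxy-6-methyl-2-nonacosylchroman-4-one F8.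
- Dehydrogenation with DDQ (dioxane, reflux) erases the stereocentre and gives 9. Compound 9 enters step 4 at the point where (CF3CO)2O, catalyst and oxidant are added.

**Further compounds**
F1 | step 4 | 1-(2,4,6-trihydroxy-3-methylphenyl)ethan-1-one | CC(=O)c1c(O)cc(O)c(C)c1O
F2 | step 4 | tetralithium enolate-tris(phenoxide) of F1 | [Li+].[Li+].[Li+].[Li+].C=C([O-])c1c([O-])cc([O-])c(C)c1[O-]
F3 | step 4 | 1-(2,4,6-trihydroxy-3-methylphenyl)dotriacontane-1,3-dione | CCCCCCCCCCCCCCCCCCCCCCCCCCCCCC(=O)CC(=O)c1c(O)cc(O)c(C)c1O
F4 | step 4 | 5,7-dihydroxy-8-methyl-2-nonacosyl-4H-chromen-4-one | CCCCCCCCCCCCCCCCCCCCCCCCCCCCCc1cc(=O)c2c(O)cc(O)c(C)c2o1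
F5 | step 3 | triacontanoyl chloride | CCCCCCCCCCCCCCCCCCCCCCCCCCCCCC(=O)Cl
F6 | step 3 | 4-acetyl-6-methyl-1,3-phenylene bis(triacontanoate) | CC(=O)c1cc(C)c(OC(=O)CCCCCCCCCCCCCCCCCCCCCCCCCCCCC)cc1OC(=O)CCCCCCCCCCCCCCCCCCCCCCCCCCCCC
F7 | step 3 | 5-hydroxy-2-methyl-4-(3-oxodotriacontanoyl)phenyl triacontanoate | CCCCCCCCCCCCCCCCCCCCCCCCCCCCCC(=O)CC(=O)c1cc(C)c(OC(=O)CCCCCCCCCCCCCCCCCCCCCCCCCCCCC)cc1O
F8 | step 1 | 7-hydroxy-6-methyl-2-nonacosylchroman-4-one (racemic) | CCCCCCCCCCCCCCCCCCCCCCCCCCCCCC1CC(=O)c2cc(C)c(O)cc2O1
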